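The route rests on disconnecting the C4–C4a bond of the chromone (ring C). In ring A, C4a is para to the oxygen on C7 and ortho to the ring oxygen O1, so a carboxyl carbon (the future C4) tethered through O1–C2=C3 can acylate it. The key step is an intramolecular Friedel–Crafts acylation that forms this bond and closes ring C in one operation, with the O3 and O7 oxygens already in place as benzyl ethers. Its precursor is an (E)-2-benzyloxy-3-aryloxy-3-arylacrylic acid, built by a one-flask Claisen acylation and enol tosylation, then addition–elimination with 3-benzyloxyphenol. Debenzylation and selective 7-O-prenylation finish the synthesis.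

Key step: step 4

Remark: chromone numbering (O1, C2, C3, C4, C4a, C7) is used for ring positions; in 5, 8, 9, 10 and 11 the descriptor E means that the ester, carboxylate, acid or acid chloride group is cis to the tosyloxy or aryloxy group on the neighbouring alkene carbon.

Step 1
Reactants: 1 methyl 2-(benzyloxy)acetate; 2 3,4-dimethoxybenzoyl chloride
Product: 5 methyl (E)-2-(benzyloxy)-3-(3,4-dimethoxyphenyl)-3-(tosyloxy)prop-2-enoate (tosyloxy cis to CO2Me), via lithium ester enolate 3 (not isolated), via lithium keto ester enolate 4 (not isolated)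
Conditions: LiN(SiMe3)2 (2.1 equiv), THF, −78 °C; 2, −78 to 0 °C; then Ts2O (1.3 equiv), 0 °C to rt
Reagents that add atoms: p-toluenesulfonic anhydride, Cc1ccc(S(=O)(=O)OS(=O)(=O)c2ccc(C)cc2)cc1
Why: Crossed Claisen C-acylation of the preformed lithium glycolate enolate 3 by the aroyl chloride should be fast at −78 °C, the second equivalent of base converts the keto ester as it forms into the chelated enolate 4, which resists a second acylation, and O-sulfonylation of 4 by the anhydride (enol tosylation of a β-keto ester enolate) should place the tosyloxy group cis to the ester because lithium bridges the two carbonyl oxygens.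

Step 2
Reactants: 5; 6 3-(benzyloxy)phenol
Product: 8 methyl (E)-2-(benzyloxy)-3-[3-(benzyloxy)phenoxy]-3-(3,4-dimethoxyphenyl)prop-2-enoate, via cesium aryloxide 7 (not isolated)
Conditions: Cs2CO3, DMF, 60 °C
Reagents that add atoms: none
Why: Addition–elimination (nucleophilic vinylic substitution): the aryloxide 7 adds to the ester-activated β-carbon and the resulting ester enolate expels tosylate before the C2–C3 bond rotates far, which should give retention and leave the aryloxy group cis to the ester.

Step 3
Reactants: 8
Product: 10 (E)-2-(benzyloxy)-3-[3-(benzyloxy)phenoxy]-3-(3,4-dimethoxyphenyl)prop-2-enoic acid, via lithium carboxylate 9 (not isolated)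
Conditions: LiOH·H2O, THF/H2O (3:1), 40 °C; then 1 M HCl, 0 °C, pH 3
Reagents that add atoms: lithium hydroxide monohydrate, [Li+].[OH-].O
Why: Saponification at the methyl ester carbonyl should outrun hydroxide attack at the fully substituted β-carbon, methanol is left out so that the aryloxy group is not exchanged, and cold acidification to pH 3 spares the enol ether.

Step 4
Reactants: 10
Product: 12 3,7-bis(benzyloxy)-2-(3,4-dimethoxyphenyl)-4H-chromen-4-one, via acid chloride 11 (not isolated)
Conditions: (COCl)2, cat. DMF, CH2Cl2, 0 °C to rt; evaporate; then SnCl4 (1.2 equiv), CH2Cl2, −78 to 0 °C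
Reagents that add atoms: none
Why: Oxalyl chloride with catalytic DMF converts acid 10 into acid chloride 11, and SnCl4 then ionises 11 to an acylium ion that is stabilised through the alkene by the aryloxy and aryl groups on the future C2 and held next to ring A because the aryloxy group is cis to the carbonyl; attack by the arene carbon ortho to O1 and loss of HCl from the arenium ion give the chromone. The closest known reaction type is the intramolecular Friedel–Crafts acylation of β-aryloxyacrylic acids or their chlorides to chromones and flavones, the ring-closing stage of the Simonis and Ruhemann syntheses. Ring C, a six-membered pyranone, closes by C4–C4a bond formation, the arene attacking the acylium carbon in a 6-exo mode with the C=O left outside the new ring. No stereocentre is formed. The step needs site selectivity for the ring A carbon para to the benzyloxy group over the carbon between the two oxygens, which is flanked on both sides and shielded by the benzyl ether, and for ring A over both the unactivated phenyl ring of the O3 benzyl group and the dimethoxyphenyl ring, where closure would give a strained five-membered indenone and is open only to the other alkene isomer. Both benzyl ethers are expected to hold at low temperature with a slight excess of SnCl4, and the acid-labile prenyl group is not yet present.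

Step 5
Reactants: 12
Product: 13 2-(3,4-dimethoxyphenyl)-3,7-dihydroxy-4H-chromen-4-one
Conditions: H2 (1 atm), 10% Pd/C, THF/MeOH (1:1), rt
Reagents that add atoms: none
Why: Catalytic hydrogenolysis should cleave both the aryl benzyl ether at O7 and the enol benzyl ether at O3 under 1 atm of hydrogen, conditions under which the chromone C2=C3 bond and the aryl methyl ethers are inert.

Step 6
Reactants: 13; 14 prenyl bromide (1-bromo-3-methylbut-2-ene)
Product: 16 2-(3,4-dimethoxyphenyl)-3-hydroxy-7-[(3-methylbut-2-en-1-yl)oxy]-4H-chromen-4-one (target), via potassium 7-phenoxide 15 (not isolated)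
Conditions: K2CO3 (1.0 equiv), DMF, 0 °C; then 14 (1.05 equiv), 0 °C to rt
Reagents that add atoms: none
Why: Williamson etherification under base-limited control: the 7-OH is a vinylogous carboxylic acid (para to the C4 carbonyl) and clearly more acidic than the 3-OH, which is also hydrogen-bonded to the C4 carbonyl, so one equivalent of K2CO3 should generate mainly phenoxide 15, which attacks prenyl bromide at its primary carbon (SN2).

Compound list
1 | methyl 2-(benzyloxy)acetate | COC(=O)COCc1ccccc1 | starting material
2 | 3,4-dimethoxybenzoyl chloride | COc1ccc(C(=O)Cl)cc1OC | starting material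
3 | lithium enolate of methyl 2-(benzyloxy)acetate (OLi cis to OBn) | [Li+].[O-]/C(OC)=C\OCc1ccccc1 | intermediate
4 | chelated lithium enolate of methyl 2-(benzyloxy)-3-(3,4-dimethoxyphenyl)-3-oxopropanoate (enolate oxygen cis to CO2Me) | COC(=O)/C(OCc1ccccc1)=C(\[O-])c1ccc(OC)c(OC)c1.[Li+] | intermediate
5 | methyl (E)-2-(benzyloxy)-3-(3,4-dimethoxyphenyl)-3-(tosyloxy)prop-2-enoate | COC(=O)/C(OCc1ccccc1)=C(\OS(=O)(=O)c1ccc(C)cc1)c1ccc(OC)c(OC)c1 | intermediate
6 | 3-(benzyloxy)phenol | Oc1cccc(OCc2ccccc2)c1 | starting material
7 | cesium 3-(benzyloxy)phenoxide | [Cs+].[O-]c1cccc(OCc2ccccc2)c1 | intermediate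
8 | methyl (E)-2-(benzyloxy)-3-[3-(benzyloxy)phenoxy]-3-(3,4-dimethoxyphenyl)prop-2-enoate | COC(=O)/C(OCc1ccccc1)=C(\Oc1cccc(OCc2ccccc2)c1)c1ccc(OC)c(OC)c1 | intermediate
9 | lithium (E)-2-(benzyloxy)-3-[3-(benzyloxy)phenoxy]-3-(3,4-dimethoxyphenyl)prop-2-enoate | [Li+].[O-]C(=O)/C(OCc1ccccc1)=C(\Oc1cccc(OCc2ccccc2)c1)c1ccc(OC)c(OC)c1 | intermediate
10 | (E)-2-(benzyloxy)-3-[3-(benzyloxy)phenoxy]-3-(3,4-dimethoxyphenyl)prop-2-enoic acid | O=C(O)/C(OCc1ccccc1)=C(\Oc1cccc(OCc2ccccc2)c1)c1ccc(OC)c(OC)c1 | intermediate
11 | (E)-2-(benzyloxy)-3-[3-(benzyloxy)phenoxy]-3-(3,4-dimethoxyphenyl)prop-2-enoyl chloride | O=C(Cl)/C(OCc1ccccc1)=C(\Oc1cccc(OCc2ccccc2)c1)c1ccc(OC)c(OC)c1 | intermediate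
12 | 3,7-bis(benzyloxy)-2-(3,4-dimethoxyphenyl)-4H-chromen-4-one | COc1ccc(-c2oc3cc(OCc4ccccc4)ccc3c(=O)c2OCc2ccccc2)cc1OC | intermediate
13 | 2-(3,4-dimethoxyphenyl)-3,7-dihydroxy-4H-chromen-4-one | COc1ccc(-c2oc3cc(O)ccc3c(=O)c2O)cc1OC | intermediate
14 | prenyl bromide (1-bromo-3-methylbut-2-ene) | CC(C)=CCBr | starting material
15 | potassium 2-(3,4-dimethoxyphenyl)-3-hydroxy-4-oxo-4H-chromen-7-olate | COc1ccc(-c2oc3cc([O-])ccc3c(=O)c2O)cc1OC.[K+] | intermediate
16 | 2-(3,4-dimethoxyphenyl)-3-hydroxy-7-[(3-methylbut-2-en-1-yl)oxy]-4H-chromen-4-one | COc1ccc(-c2oc3cc(OCC=C(C)C)ccc3c(=O)c2O)cc1OC | target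

Total step count: 6. Longest linear sequence: 6 steps (1 and 2 to 16).

Steps most likely to fail

Step 4 (key step). The acylation may go to the ring A carbon between the two oxygens, a benzyl ether may be lost by chelation to the Lewis acid before the ring has closed, or the alkene may isomerise and close onto the dimethoxyphenyl ring. Loss of the O3 benzyl group after ring closure would be harmless, since that material converges on 13 in step 5. The fallback closes the same C4–C4a bond by an anionic route; it sets out from 6 and 5 and returns at 12. Phenol 6 is brominated ortho to the hydroxyl and para to the benzyloxy group (NBS, catalytic i-Pr2NH, CH2Cl2, 0 °C) to give 5-(benzyloxy)-2-bromophenol F1. Its salt, cesium 5-(benzyloxy)-2-bromophenoxide F2 (Cs2CO3, DMF, 60 °C), displaces the tosylate of 5 as in step 2 to give methyl (E)-2-(benzyloxy)-3-[5-(benzyloxy)-2-bromophenoxy]-3-(3,4-dimethoxyphenyl)prop-2-enoate F3. Bromine–lithium exchange with n-BuLi in THF at −100 °C gives the aryllithium methyl (E)-2-(benzyloxy)-3-[5-(benzyloxy)-2-lithiophenoxy]-3-(3,4-dimethoxyphenyl)prop-2-enoate F4, which should attack its own ester carbonyl and expel methoxide (Parham-type cycloacylation) to give 12. The bromine fixes the site of closure and no Lewis acid touches the benzyl ethers.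

Step 2. Addition to the hindered, donor-substituted β-carbon may be slow, the aryloxide may instead attack sulfur and strip the tosyl group, or the alkene geometry may erode.

Step 6. Alkylation may also occur at O3, giving the 3-ether or the 3,7-diether, once proton exchange between the two hydroxyls competes. The fallback differentiates the hydroxyls through esters; it sets out from 13 and returns at 16. Acetylation (Ac2O, pyridine, rt) gives 2-(3,4-dimethoxyphenyl)-4-oxo-4H-chromene-3,7-diyl diacetate F5. The more labile aryl acetate at O7 is removed selectively (PhSH, imidazole, NMP, 0 °C) to give 2-(3,4-dimethoxyphenyl)-7-hydroxy-4-oxo-4H-chromen-3-yl acetate F6. Its salt, potassium 3-acetoxy-2-(3,4-dimethoxyphenyl)-4-oxo-4H-chromen-7-olate F7 (K2CO3, acetone, rt), is alkylated by 14 to give 2-(3,4-dimethoxyphenyl)-7-[(3-methylbut-2-en-1-yl)oxy]-4-oxo-4H-chromen-3-yl acetate F8. Methanolysis (K2CO3, MeOH, rt) releases 16 without touching the prenyl ether.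

Further compounds
F1 | step 4 | 5-(benzyloxy)-2-bromophenol | Oc1cc(OCc2ccccc2)ccc1Br
F2 | step 4 | cesium 5-(benzyloxy)-2-bromophenoxide | [Cs+].[O-]c1cc(OCc2ccccc2)ccc1Br
F3 | step 4 | methyl (E)-2-(benzyloxy)-3-[5-(benzyloxy)-2-bromophenoxy]-3-(3,4-dimethoxyphenyl)prop-2-enoate | COC(=O)/C(OCc1ccccc1)=C(\Oc1cc(OCc2ccccc2)ccc1Br)c1ccc(OC)c(OC)c1
F4 | step 4 | methyl (E)-2-(benzyloxy)-3-[5-(benzyloxy)-2-lithiophenoxy]-3-(3,4-dimethoxyphenyl)prop-2-enoate | COC(=O)/C(OCc1ccccc1)=C(\Oc1cc(OCc2ccccc2)ccc1[Li])c1ccc(OC)c(OC)c1
F5 | step 6 | 2-(3,4-dimethoxyphenyl)-4-oxo-4H-chromene-3,7-diyl diacetate | COc1ccc(-c2oc3cc(OC(C)=O)ccc3c(=O)c2OC(C)=O)cc1OC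
F6 | step 6 | 2-(3,4-dimethoxyphenyl)-7-hydroxy-4-oxo-4H-chromen-3-yl acetate | COc1ccc(-c2oc3cc(O)ccc3c(=O)c2OC(C)=O)cc1OC
F7 | step 6 | potassium 3-acetoxy-2-(3,4-dimethoxyphenyl)-4-oxo-4H-chromen-7-olate | COc1ccc(-c2oc3cc([O-])ccc3c(=O)c2OC(C)=O)cc1OC.[K+]
F8 | step 6 | 2-(3,4-dimethoxyphenyl)-7-[(3-methylbut-2-en-1-yl)oxy]-4-oxo-4H-chromen-3-yl acetate | COc1ccc(-c2oc3cc(OCC=C(C)C)ccc3c(=O)c2OC(C)=O)cc1OC
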